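# Proposed total synthesis of CNP0478950.1 by a polarity-alternating radical bicyclisation

## Analysis of the target

Labdane numbering is used throughout. Ring A is C1–C5 with C10 and ring B is C5–C10. C11–C12 link C9 to the butenolide (C13–C16). C17 is the carboxyl carbon on C8, C18 and C19 are the methyl and carboxyl carbons on C4, and C20 is the methyl on C10.

- The target is a trans-decalin with five stereocentres, (4S,5R,8R,9S,10R). Two are quaternary (C4, with C19 axial and syn to C20, and C10). The C5 hydrogen is anti to C20, and C8 (carboxyl C17) and C9 (side chain) form a trans-diequatorial pair.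
- C4, C5, C10 and C9 cannot be epimerised and must be set under kinetic control. C8 lies α to a carboxyl group and its required configuration is the thermodynamic one.
- The sensitive groups are the α-alkylbutenolide (opened by hydroxide, reduced by hydrides, a radical and Michael acceptor) and the neopentyl, axial C19 carboxyl group. Esters of C19 cannot be hydrolysed, so whatever sits on C19 must leave by another mechanism.
- The feature that suggests the strategy is the placement of the two carboxyl carbons. C19 on C4 and C17 on C8 mark the two ends of the array C4–C5–C10–C9–C8, which contains both ring-closing bonds: C4–C5 of ring A and C9–C10 of ring B.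
- A carboxyl-activated C4 can carry an electrophilic radical, the alkene C5=C10 relays it as a nucleophilic tertiary radical, and an unsaturated ester at C8=C9 accepts it. The polarity therefore alternates correctly along the whole chain.
- The difficulty sits in three places: absolute control in a cascade that starts from an achiral chain, the (Z)-geometry of the acceptor that decides C9, and an end game that frees two acids without harming the butenolide.

## Retrosynthetic reasoning

**C12–C13 (butenolide last).** The target 22 is cut between C12 and C13 into the vinyl diacid 19 and bromobutenolide 20. The forward reaction is a hydroboration to borane 21 followed by an sp3–sp2 cross-coupling. Cutting here keeps the butenolide out of every radical, basic and reducing step, and the coupling has to tolerate two free carboxyl groups.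

**C11=C12 from a lactone.** The vinyl group of 19 is traced to the trans-fused lactone acid 16. A selenium nucleophile opens the lactone at C12 (17), and the selenoxide 18 eliminates. The lactone is chosen because it masks C17, turns the C12 oxygen into a leaving group, and exists only in a stable trans-fused form, which fixes C8.

**C3 oxygen, auxiliary and both esters in one operation.** Lactone acid 16 is traced to the bicyclic keto diester 12. Under Wolff–Kishner conditions the C3 hydrazone 13 should acylate on the neighbouring C19 ester (pyrazolinone 14), which expels alcohol 1 from an ester that cannot be hydrolysed. Base then removes the nitrogen, saponifies C17 and gives hydroxy diacid 15. The C3 ketone that the key step needs as an activating group thus becomes the handle that frees C19.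

**C4–C5 and C9–C10 (key disconnection).** Both rings of 12 are opened to the acyclic keto ester 11. The forward reaction is an oxidative radical bicyclisation: a C4 radical stabilised by C19 and the C3 ketone, relay through C5=C10, and termination on the C8=C9 enoate that already carries C17. It has to set C4, C5, C10 and C9 in one step from a chain with no stereocentre. The ester of alcohol 1 supplies the absolute sense and the (Z)-enoate supplies C9.

**C1–C2.** Chain 11 is cut between C1 and C2 into the keto ester 3 (from alcohol 1 and ester 2) and the allylic bromide 10. The forward reaction is a dianion γ-alkylation, which joins the initiator to the relay-acceptor half in one step.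

**C1 oxygenation and C8=C9.** Bromide 10 comes from alcohol 9 and this from the (Z)-enoate 8 by allylic oxidation of the (E)-methyl group. Enoate 8 is cut at C8=C9 into phosphonate 6 and aldehyde 7 (Z-selective olefination). Phosphonate 6 is cut at C7–C8 into phosphonoacetate 4 and bromide 5.

## Alternatives that were turned down

**Alternative 1:** the textbook disconnection takes both rings from a Robinson annulation, that is from the (S)-Wieland–Miescher ketone A1, and then dresses the decalin.
- Forward key step: reductive carboxylation–methylation of the enone would give the keto ester A2, with C4 set by alkylation anti to C20. C3 must then be deoxygenated, the C9 ketone turned into C9–H bearing the two-carbon chain, and C8 carboxylated.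
- Turned down because no step forms more than one skeletal bond or more than one stereocentre. C8 and C9 have to be built next to the quaternary C10 through a hindered ketone, where olefination and enolate chemistry are slow and poorly regioselective. Two deoxygenations and two homologations would put the sequence well above fifteen linear steps before the butenolide is attached.

**Alternative 2:** a reductive radical bicyclisation started from an epoxide.
- Forward key step: Sharpless epoxidation of alcohol 9 and acetylation would give the epoxy polyene A5. A trivalent titanium single-electron reductant would open it to the tertiary C4 radical, which could run through the same relay and enoate termination to the hydroxy ester A6. The absolute configuration would come from a catalytic step, and the final radical would be reduced cleanly to a titanium enolate.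
- Turned down because the C4 radical carries a methyl and an acetoxymethyl group and rotates freely. Nothing makes the oxygenated carbon axial; the larger group should prefer the equatorial site and give the C4 epimer. A6 would also need deoxygenation at C3 and a two-stage oxidation of C19, three to four steps more than the route chosen.

**Alternative 3:** a chiral-pool degradation that maps ring C of podocarpic acid A3 onto the two appendages.
- Forward key step: A3 already holds C4, C5 and C10 with C19 as the acid. Reduction of the phenol ring, then cleavage of the C13–C14 bond with excision of C13, would leave C14 as the C17 carboxyl and C11–C12 as the tether, that is the triacid A4.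
- Turned down because it builds nothing and cuts much. The aromatic ring has to be reduced, C8 and C9 set by protonation, the ring cut regioselectively between two similar methylene flanks of a C12 ketone, one carbon removed, and the C12 carboxyl of A4 then reduced in the presence of two others. That is more redox steps than the whole chosen route, and it rests on a scarce natural product.

Key step: step 7

## Assumptions

- The sense of induction of the 8-phenylmenthyl ester in step 7 is taken from the stacking model given there. If the opposite sense holds, the enantiomer of 1 is used and nothing else changes.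
- Aldehyde 7 and 3-bromofuran-2(5H)-one (20) are taken as catalogue compounds.
- Labdane atom numbers of the target are used for the corresponding atoms of all intermediates.

## Route

Step 1
Reactants: 1 (−)-8-phenylmenthol, (1R,2S,5R)-5-methyl-2-(2-phenylpropan-2-yl)cyclohexan-1-ol; 2 ethyl 2-methyl-3-oxobutanoate
Product: 3 (1R,2S,5R)-5-methyl-2-(2-phenylpropan-2-yl)cyclohexyl 2-methyl-3-oxobutanoate (epimers at the acyl C2)
Conditions: DMAP (0.3 equiv), toluene, reflux, 4 Å molecular sieves
Reagents that add atoms: none
Why: DMAP-catalysed transesterification of a β-keto ester with a hindered secondary alcohol, driven by removal of the liberated alcohol; the acyl C2 stereocentre is irrelevant because it becomes the planar radical centre in step 7.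

Step 2
Reactants: 4 methyl 2-[bis(2,2,2-trifluoroethoxy)phosphoryl]acetate; 5 5-bromo-2-methylpent-2-ene
Product: 6 methyl 2-[bis(2,2,2-trifluoroethoxy)phosphoryl]-6-methylhept-5-enoate (racemic)
Conditions: NaH, NaI (cat.), DMSO, 25 → 50 °C
Reagents that add atoms: none
Why: C-alkylation of the stabilised phosphonoacetate anion with a primary homoallylic bromide under iodide catalysis gives the α-branched Still–Gennari reagent; a second alkylation is slowed by the tertiary, less acidic C–H.

Step 3
Reactants: 6 methyl 2-[bis(2,2,2-trifluoroethoxy)phosphoryl]-6-methylhept-5-enoate; 7 3-[(tert-butyldimethylsilyl)oxy]propanal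
Product: 8 methyl (2Z)-5-[(tert-butyldimethylsilyl)oxy]-2-(4-methylpent-3-en-1-yl)pent-2-enoate
Conditions: KN(SiMe3)2, 18-crown-6, THF, −78 °C
Reagents that add atoms: none
Why: Still–Gennari olefination: the electron-poor phosphonate with a dissociated potassium counter-ion eliminates from the kinetic adduct and places the ester cis to the aldehyde-derived chain. This is the (Z)-geometry (C11 trans to C7) that step 7 translates into the C9 configuration; any (E)-isomer is removed by chromatography.

Step 4
Reactants: 8 methyl (2Z)-5-[(tert-butyldimethylsilyl)oxy]-2-(4-methylpent-3-en-1-yl)pent-2-enoate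
Product: 9 methyl (2Z)-5-[(tert-butyldimethylsilyl)oxy]-2-[(3E)-5-hydroxy-4-methylpent-3-en-1-yl]pent-2-enoate
Conditions: SeO2 (0.3 equiv), t-BuOOH, salicylic acid (cat.), CH2Cl2, 0 → 25 °C
Reagents that add atoms: tert-butyl hydroperoxide, CC(C)(C)OO
Why: SeO2-catalysed allylic oxidation (ene reaction, then [2,3]-sigmatropic shift) attacks only the electron-rich trisubstituted alkene and, by its usual selectivity, the methyl group trans to the chain. This gives the (E)-allylic alcohol whose carbinol carbon becomes C1; the enoate and its allylic positions are deactivated.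

Step 5
Reactants: 9 methyl (2Z)-5-[(tert-butyldimethylsilyl)oxy]-2-[(3E)-5-hydroxy-4-methylpent-3-en-1-yl]pent-2-enoate
Product: 10 methyl (2Z)-2-[(3E)-5-bromo-4-methylpent-3-en-1-yl]-5-[(tert-butyldimethylsilyl)oxy]pent-2-enoate
Conditions: CBr4, PPh3, CH2Cl2, 0 °C
Reagents that add atoms: carbon tetrabromide, BrC(Br)(Br)Br
Why: Appel bromination of the primary allylic alcohol under neutral conditions should proceed without allylic transposition and without loss of the silyl ether.

Step 6
Reactants: 3 (1R,2S,5R)-5-methyl-2-(2-phenylpropan-2-yl)cyclohexyl 2-methyl-3-oxobutanoate; 10 methyl (2Z)-2-[(3E)-5-bromo-4-methylpent-3-en-1-yl]-5-[(tert-butyldimethylsilyl)oxy]pent-2-enoate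
Product: 11 (1R,2S,5R)-8-phenylmenthyl (6E,10Z)-13-[(tert-butyldimethylsilyl)oxy]-10-(methoxycarbonyl)-2,6-dimethyl-3-oxotrideca-6,10-dienoate (epimers at C2)
Conditions: NaH, THF, 0 °C; n-BuLi, 0 °C; then 10, −78 → 0 °C
Reagents that add atoms: none
Why: γ-Alkylation of the acetoacetate dianion: the more basic terminal carbanion is alkylated by the allylic bromide at low temperature much faster than it adds to the hindered trisubstituted enoate. This forms the C1–C2 bond and completes the acyclic chain.

Step 7
Reactants: 11 (1R,2S,5R)-8-phenylmenthyl (6E,10Z)-13-[(tert-butyldimethylsilyl)oxy]-10-(methoxycarbonyl)-2,6-dimethyl-3-oxotrideca-6,10-dienoate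
Product: 12 17-methyl 19-[(1R,2S,5R)-8-phenylmenthyl] (4R,5R,9S,10R)-12-[(tert-butyldimethylsilyl)oxy]-3-oxo-13,14,15,16-tetranorlabdane-17,19-dioate (trans-decalin; both C8 epimers)
Conditions: Mn(OAc)3·2H2O (2.2 equiv), AcOH–EtOH (4:1), degassed, 25 °C
Reagents that add atoms: none
Why: Mn(OAc)3 forms the manganese enolate of the 2-methyl-3-oxo ester and oxidises it to the electrophilic C4 radical, which adds 6-endo-trig to C5 of the electron-rich (E)-trisubstituted alkene (ring A); the nucleophilic tertiary C10 radical then adds 6-endo-trig to C9, the β-carbon of the (Z)-enoate (ring B), and the electrophilic α-ester radical at C8, which trivalent manganese does not oxidise, is quenched by hydrogen abstraction from ethanol. The closest known reaction type is the oxidative radical bicyclisation of unsaturated 2-methyl-3-oxo esters with trivalent manganese to trans-decalones bearing an axial ester, together with polarity-alternating radical polyene cyclisations in which a tertiary radical is relayed through the β-carbon of an unsaturated nitrile or ester. Ring A closes through a chair in which the ester on the planar C4 radical lies anti to the ketone oxygen and therefore ends axial (C19 β, C18 α), while the (E)-alkene places C6 equatorial (5α-H). Ring B closes through a second chair with C20 axial on the C10 radical (trans fusion) and, because C11 is trans to C7 in the (Z)-enoate, with C11 equatorial (9α-H). The absolute sense is fixed in the first bond formation: the phenyl group of the 8-phenylmenthyl ester stacks over one face of the dicarbonyl radical, the alkene adds to the open face, and the minor series is a diastereomer of 12 that should be removable by chromatography at this stage. C8 is formed without control in the hydrogen transfer and is corrected in step 8. The step needs endo closure twice, which the methyl on C10 and the ester on C8 secure by blocking the exo carbons and stabilising the endo radicals, and it needs the second closure to outrun interception of the C10 radical, which the polarity match with the enoate and the absence of a copper co-oxidant should secure.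

Step 8
Reactants: 12 17-methyl 19-[(1R,2S,5R)-8-phenylmenthyl] (4R,5R,9S,10R)-12-[(tert-butyldimethylsilyl)oxy]-3-oxo-13,14,15,16-tetranorlabdane-17,19-dioate
Product: 16 (4S,5R,8R,9S,10R)-17-oxo-12,17-epoxy-13,14,15,16-tetranorlabdan-19-oic acid (trans-fused δ-lactone acid), via C3 hydrazone 13 (not isolated), via fused pyrazolinone 14 (not isolated), via hydroxy diacid 15 (not isolated)
Conditions: N2H4·H2O, diethylene glycol, 130 °C; KOH, 200 °C; then aq. HCl, THF, 50 °C
Reagents that add atoms: potassium hydroxide, [K+].[OH-]
Why: Wolff–Kishner reduction of an α,α-disubstituted β-keto ester (Huang-Minlon modification): hydrazone 13 should acylate intramolecularly on the neighbouring C19 ester, which expels the otherwise unhydrolysable 8-phenylmenthyl alkoxide and gives pyrazolinone 14; hot KOH then opens the acyl diazene tautomer with loss of N2, leaving C3 as a methylene and C19 as the carboxylate. The same conditions saponify the C17 ester, cleave the silyl ether and equilibrate C8 to the equatorial 8β-H epimer (through the ester before hydrolysis and through the carboxylate dianion at 200 °C). Acidification closes the trans-fused δ-lactone from 15, which masks C17 and activates C12.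

Step 9
Reactants: 16 (4S,5R,8R,9S,10R)-17-oxo-12,17-epoxy-13,14,15,16-tetranorlabdan-19-oic acid
Product: 17 (4S,5R,8R,9S,10R)-12-(phenylselanyl)-13,14,15,16-tetranorlabdane-17,19-dioic acid
Conditions: PhSeH, NaH, DMF, 110 °C; then aq. HCl
Reagents that add atoms: benzeneselenol, [SeH]c1ccccc1
Why: SN2 opening of a lactone at the alkyl carbon by the soft, weakly basic benzeneselenolate exchanges C12–O for C12–Se and releases the C17 carboxylate without touching C8.

Step 10
Reactants: 17 (4S,5R,8R,9S,10R)-12-(phenylselanyl)-13,14,15,16-tetranorlabdane-17,19-dioic acid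
Product: 19 (4S,5R,8R,9S,10R)-13,14,15,16-tetranorlabd-11-ene-17,19-dioic acid (9-vinyl diacid), via selenoxide 18 (not isolated)
Conditions: H2O2 (30 %), pyridine, THF, 0 → 45 °C
Reagents that add atoms: none
Why: Oxidation at selenium and syn-elimination of selenoxide 18, for which only the C11 hydrogens are available, should give the terminal alkene; pyridine intercepts the selenenic acid before it can add back to the alkene.

Step 11
Reactants: 19 (4S,5R,8R,9S,10R)-13,14,15,16-tetranorlabd-11-ene-17,19-dioic acid; 20 3-bromofuran-2(5H)-one
Product: 22 (4S,5R,8R,9S,10R)-16-oxo-15,16-epoxylabd-13-ene-17,19-dioic acid (the target), via alkylborane 21 (not isolated)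
Conditions: 9-BBN (4 equiv), THF, 0 → 25 °C; then 20, Pd(dppf)Cl2 (5 mol %), AsPh3, Cs2CO3, DMF–H2O, 25 → 40 °C; then aq. HCl
Reagents that add atoms: none
Why: Anti-Markovnikov hydroboration of the monosubstituted alkene and B-alkyl Suzuki–Miyaura coupling with the α-bromobutenolide form C12–C13 and deliver the intact butenolide in the last step. The carboxyl groups are carried as their 9-BBN carboxylates and are released on acidification, which also recloses any butenolide opened by the base.

## Compound list

1 | (−)-8-phenylmenthol, (1R,2S,5R)-5-methyl-2-(2-phenylpropan-2-yl)cyclohexan-1-ol | CC(C)(c1ccccc1)[C@@H]1CC[C@@H](C)C[C@H]1O | starting material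
2 | ethyl 2-methyl-3-oxobutanoate | CCOC(=O)C(C)C(C)=O | starting material
3 | (1R,2S,5R)-5-methyl-2-(2-phenylpropan-2-yl)cyclohexyl 2-methyl-3-oxobutanoate (epimers at the acyl C2) | CC(C)(c1ccccc1)[C@@H]1CC[C@@H](C)C[C@H]1OC(=O)C(C)C(C)=O | intermediate
4 | methyl 2-[bis(2,2,2-trifluoroethoxy)phosphoryl]acetate | COC(=O)CP(=O)(OCC(F)(F)F)OCC(F)(F)F | starting material
5 | 5-bromo-2-methylpent-2-ene | CC(C)=CCCBr | starting material
6 | methyl 2-[bis(2,2,2-trifluoroethoxy)phosphoryl]-6-methylhept-5-enoate (racemic) | COC(=O)C(CCC=C(C)C)P(=O)(OCC(F)(F)F)OCC(F)(F)F | intermediate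
7 | 3-[(tert-butyldimethylsilyl)oxy]propanal | O=CCCO[Si](C)(C)C(C)(C)C | starting material
8 | methyl (2Z)-5-[(tert-butyldimethylsilyl)oxy]-2-(4-methylpent-3-en-1-yl)pent-2-enoate | COC(=O)/C(CCC=C(C)C)=C\CCO[Si](C)(C)C(C)(C)C | intermediate
9 | methyl (2Z)-5-[(tert-butyldimethylsilyl)oxy]-2-[(3E)-5-hydroxy-4-methylpent-3-en-1-yl]pent-2-enoate | COC(=O)/C(CC/C=C(\C)CO)=C\CCO[Si](C)(C)C(C)(C)C | intermediate
10 | methyl (2Z)-2-[(3E)-5-bromo-4-methylpent-3-en-1-yl]-5-[(tert-butyldimethylsilyl)oxy]pent-2-enoate | COC(=O)/C(CC/C=C(\C)CBr)=C\CCO[Si](C)(C)C(C)(C)C | intermediate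
11 | (1R,2S,5R)-8-phenylmenthyl (6E,10Z)-13-[(tert-butyldimethylsilyl)oxy]-10-(methoxycarbonyl)-2,6-dimethyl-3-oxotrideca-6,10-dienoate (epimers at C2) | CC(C)(c1ccccc1)[C@@H]1CC[C@@H](C)C[C@H]1OC(=O)C(C)C(=O)CC/C(C)=C/CC/C(C(=O)OC)=C/CCO[Si](C)(C)C(C)(C)C | intermediate
12 | 17-methyl 19-[(1R,2S,5R)-8-phenylmenthyl] (4R,5R,9S,10R)-12-[(tert-butyldimethylsilyl)oxy]-3-oxo-13,14,15,16-tetranorlabdane-17,19-dioate (both C8 epimers) | C[C@]12CCC(=O)[C@](C)(C(=O)O[C@@H]3C[C@H](C)CC[C@H]3C(C)(C)c3ccccc3)[C@@H]1CCC(C(=O)OC)[C@@H]2CCO[Si](C)(C)C(C)(C)C | intermediate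
13 | C3 hydrazone of 12 | C[C@]12CCC(=NN)[C@](C)(C(=O)O[C@@H]3C[C@H](C)CC[C@H]3C(C)(C)c3ccccc3)[C@@H]1CCC(C(=O)OC)[C@@H]2CCO[Si](C)(C)C(C)(C)C | intermediate (not isolated)
14 | ring-A-fused 4,4-disubstituted 2-pyrazolin-5-one (N2=C3, N1–C19 amide; C17 methyl ester and silyl ether still in place) | C[C@]12CCC3=NNC(=O)[C@]3(C)[C@@H]1CCC(C(=O)OC)[C@@H]2CCO[Si](C)(C)C(C)(C)C | intermediate (not isolated)
15 | (4S,5R,8R,9S,10R)-12-hydroxy-13,14,15,16-tetranorlabdane-17,19-dioic acid | C[C@]12CCC[C@](C)(C(=O)O)[C@@H]1CC[C@@H](C(=O)O)[C@@H]2CCO | intermediate (not isolated)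
16 | (4S,5R,8R,9S,10R)-17-oxo-12,17-epoxy-13,14,15,16-tetranorlabdan-19-oic acid (trans-fused δ-lactone acid) | C[C@]12CCC[C@](C)(C(=O)O)[C@@H]1CC[C@H]3C(=O)OCC[C@H]23 | intermediate
17 | (4S,5R,8R,9S,10R)-12-(phenylselanyl)-13,14,15,16-tetranorlabdane-17,19-dioic acid | C[C@]12CCC[C@](C)(C(=O)O)[C@@H]1CC[C@@H](C(=O)O)[C@@H]2CC[Se]c1ccccc1 | intermediate
18 | selenoxide of 17 | C[C@]12CCC[C@](C)(C(=O)O)[C@@H]1CC[C@@H](C(=O)O)[C@@H]2CC[Se](=O)c1ccccc1 | intermediate (not isolated)
19 | (4S,5R,8R,9S,10R)-13,14,15,16-tetranorlabd-11-ene-17,19-dioic acid (9-vinyl diacid) | C[C@]12CCC[C@](C)(C(=O)O)[C@@H]1CC[C@@H](C(=O)O)[C@@H]2C=C | intermediate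
20 | 3-bromofuran-2(5H)-one | O=C1OCC=C1Br | starting material
21 | 12-(9-borabicyclo[3.3.1]nonan-9-yl) adduct of 19, carboxyl groups as 9-BBN carboxylates | C[C@]12CCC[C@](C)(C(=O)OB3C4CCCC3CCC4)[C@@H]1CC[C@@H](C(=O)OB1C3CCCC1CCC3)[C@@H]2CCB1C2CCCC1CCC2 | intermediate (not isolated)
22 | (4S,5R,8R,9S,10R)-16-oxo-15,16-epoxylabd-13-ene-17,19-dioic acid (CNP0478950.1) | C[C@]12CCC[C@](C)(C(=O)O)[C@@H]1CC[C@@H](C(=O)O)[C@@H]2CCC1=CCOC1=O | target

## Step count and risk

Total step count: 11 steps.
Longest linear sequence: 10 steps (steps 2 to 11); step 1 is a one-step side branch.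

Least certain steps:

**Step 7 (key step).**
- What may go wrong: interception of the tertiary C10 radical (oxidation to the cation by trivalent manganese, or hydrogen abstraction from the solvent) before ring B closes; slow chain termination at the stabilised C8 radical, allowing disproportionation; only moderate discrimination of the two faces of the C4 radical by the auxiliary.
- Fallback: a bromine-atom-transfer version of the same bicyclisation, in which the last radical is quenched by fast halogen transfer instead of hydrogen transfer. It sets out from 11. Deprotonation with NaH and bromination with N-bromosuccinimide would give the α-bromo keto ester F1. Initiation with Et3B and air in toluene at −78 °C would propagate a chain in which the C8 radical abstracts bromine from F1 and delivers the 8-bromo bicycle F2. Reduction of the tertiary α-bromo ester with Zn in AcOH comes back to the route at 12.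

**Step 8.**
- What may go wrong: Wolff–Kishner decomposition of hydrazone 13 before it has acylated on the hindered C19 ester, which would leave the auxiliary on an ester that cannot be hydrolysed; retro-Claisen cleavage of the non-enolisable β-keto ester by hydroxide before the hydrazone has formed; incomplete equilibration at C8.
- Fallback: stepwise deoxygenation and reductive removal of the auxiliary. It sets out from 12. p-Toluenesulfonylhydrazide would give the tosylhydrazone F3. Reduction with catecholborane and decomposition with NaOAc, followed by NaOMe in MeOH (C8 equilibration, safe once the ketone is gone), would give the deoxo diester F4. LiAlH4 would reduce both esters to the diol F5 and return alcohol 1. Catalytic TEMPO with NaOCl and NaClO2 would oxidise both primary alcohols to the diacid silyl ether F6. Aqueous HCl would remove the silyl group and close the lactone through 15, which comes back to the route at 16.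

**Step 11.**
- What may go wrong: consumption of the borane by the free carboxyl groups followed by slow transmetalation or protodeboronation; base-induced decomposition of the bromobutenolide before coupling.
- Fallback: form C12–C13 by enolate alkylation and a sulfoxide elimination instead of cross-coupling. It sets out from 16. Me3SiI would open the lactone to the iodo diacid F7. tert-Butyl 2,2,2-trichloroacetimidate under acid catalysis would give the di-tert-butyl ester F8. The lithium enolate of 3-(phenylsulfanyl)dihydrofuran-2(3H)-one would be alkylated by F8 to give the sulfanyl lactone F9. Oxidation with mCPBA and heating in toluene (syn-elimination toward the ring) would give the butenolide diester F10. CF3CO2H would cleave both tert-butyl esters and come back to the route at 22.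

**Step 3.**
- What may go wrong: erosion of the Z-selectivity with the α-branched phosphonate, which would carry the wrong geometry into step 7 and invert C9.
- Fallback: set the enoate geometry by syn-hydrometalation of an alkyne instead of a kinetic olefination. It sets out from 7. Ohira–Bestmann homologation would give the alkyne F11. Lithiation and methyl chloroformate would give the ynoate F12. Palladium-catalysed syn-hydrostannation (Bu3SnH, Pd(PPh3)4) would give the α-stannyl enoate F13. Iododestannylation with I2 would give the α-iodo enoate F14 with retention. B-alkyl Suzuki–Miyaura coupling (Pd(dppf)Cl2, AsPh3, Cs2CO3) with the borane F15, made from 4-methylpenta-1,3-diene and 9-BBN, comes back to the route at 8.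

## Further compounds

F1 | step 7 | (1R,2S,5R)-8-phenylmenthyl (6E,10Z)-2-bromo-13-[(tert-butyldimethylsilyl)oxy]-10-(methoxycarbonyl)-2,6-dimethyl-3-oxotrideca-6,10-dienoate | CC(C)(c1ccccc1)[C@@H]1CC[C@@H](C)C[C@H]1OC(=O)C(C)(Br)C(=O)CC/C(C)=C/CC/C(C(=O)OC)=C/CCO[Si](C)(C)C(C)(C)C
F2 | step 7 | 8-bromo derivative of 12 (C8 epimers) | C[C@]12CCC(=O)[C@](C)(C(=O)O[C@@H]3C[C@H](C)CC[C@H]3C(C)(C)c3ccccc3)[C@@H]1CCC(Br)(C(=O)OC)[C@@H]2CCO[Si](C)(C)C(C)(C)C
F3 | step 8 | C3 p-toluenesulfonylhydrazone of 12 | C[C@]12CCC(=NNS(=O)(=O)c3ccc(C)cc3)[C@](C)(C(=O)O[C@@H]3C[C@H](C)CC[C@H]3C(C)(C)c3ccccc3)[C@@H]1CCC(C(=O)OC)[C@@H]2CCO[Si](C)(C)C(C)(C)C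
F4 | step 8 | 17-methyl 19-[(1R,2S,5R)-8-phenylmenthyl] (4S,5R,8R,9S,10R)-12-[(tert-butyldimethylsilyl)oxy]-13,14,15,16-tetranorlabdane-17,19-dioate | C[C@]12CCC[C@](C)(C(=O)O[C@@H]3C[C@H](C)CC[C@H]3C(C)(C)c3ccccc3)[C@@H]1CC[C@@H](C(=O)OC)[C@@H]2CCO[Si](C)(C)C(C)(C)C
F5 | step 8 | 12-[(tert-butyldimethylsilyl)oxy]-13,14,15,16-tetranorlabdane-17,19-diol (8β-H) | C[C@]12CCC[C@](C)(CO)[C@@H]1CC[C@@H](CO)[C@@H]2CCO[Si](C)(C)C(C)(C)C
F6 | step 8 | (4S,5R,8R,9S,10R)-12-[(tert-butyldimethylsilyl)oxy]-13,14,15,16-tetranorlabdane-17,19-dioic acid | C[C@]12CCC[C@](C)(C(=O)O)[C@@H]1CC[C@@H](C(=O)O)[C@@H]2CCO[Si](C)(C)C(C)(C)C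
F7 | step 11 | (4S,5R,8R,9S,10R)-12-iodo-13,14,15,16-tetranorlabdane-17,19-dioic acid | C[C@]12CCC[C@](C)(C(=O)O)[C@@H]1CC[C@@H](C(=O)O)[C@@H]2CCI
F8 | step 11 | di-tert-butyl (4S,5R,8R,9S,10R)-12-iodo-13,14,15,16-tetranorlabdane-17,19-dioate | C[C@]12CCC[C@](C)(C(=O)OC(C)(C)C)[C@@H]1CC[C@@H](C(=O)OC(C)(C)C)[C@@H]2CCI
F9 | step 11 | di-tert-butyl 13-(phenylsulfanyl)-13,14-dihydro derivative of 22 (C13 epimers) | C[C@]12CCC[C@](C)(C(=O)OC(C)(C)C)[C@@H]1CC[C@@H](C(=O)OC(C)(C)C)[C@@H]2CCC1(Sc2ccccc2)CCOC1=O
F10 | step 11 | di-tert-butyl ester of 22 | C[C@]12CCC[C@](C)(C(=O)OC(C)(C)C)[C@@H]1CC[C@@H](C(=O)OC(C)(C)C)[C@@H]2CCC1=CCOC1=O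
F11 | step 3 | (but-3-yn-1-yloxy)(tert-butyl)dimethylsilane | C#CCCO[Si](C)(C)C(C)(C)C
F12 | step 3 | methyl 5-[(tert-butyldimethylsilyl)oxy]pent-2-ynoate | COC(=O)C#CCCO[Si](C)(C)C(C)(C)C
F13 | step 3 | methyl (2E)-5-[(tert-butyldimethylsilyl)oxy]-2-(tributylstannyl)pent-2-enoate | COC(=O)/C([Sn](CCCC)(CCCC)CCCC)=C\CCO[Si](C)(C)C(C)(C)C
F14 | step 3 | methyl (2E)-5-[(tert-butyldimethylsilyl)oxy]-2-iodopent-2-enoate | COC(=O)/C(I)=C\CCO[Si](C)(C)C(C)(C)C
F15 | step 3 | 9-(4-methylpent-3-en-1-yl)-9-borabicyclo[3.3.1]nonane | CC(C)=CCCB1C2CCCC1CCC2
A1 | alternative 1 | (S)-Wieland–Miescher ketone, (8aS)-8a-methyl-3,4,8,8a-tetrahydronaphthalene-1,6(2H,7H)-dione | C[C@]12CCC(=O)C=C1CCCC2=O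
A2 | alternative 1 | methyl (4R,5R,10S)-3,9-dioxo-11,12,13,14,15,16,17-heptanorlabdan-19-oate (trans-decalin keto ester with C4 methyl α and ester β) | C[C@]12CCC(=O)[C@](C)(C(=O)OC)[C@@H]1CCCC2=O
A3 | alternative 3 | (+)-podocarpic acid, 12-hydroxypodocarpa-8,11,13-trien-19-oic acid | C[C@]12CCC[C@](C)(C(=O)O)[C@@H]1CCc1ccc(O)cc12
A4 | alternative 3 | (4S,5R,8R,9S,10R)-13,14,15,16-tetranorlabdane-12,17,19-trioic acid | C[C@]12CCC[C@](C)(C(=O)O)[C@@H]1CC[C@@H](C(=O)O)[C@@H]2CC(=O)O
A5 | alternative 2 | methyl (2Z)-2-{(3E)-6-[(2S,3S)-3-(acetoxymethyl)-3-methyloxiran-2-yl]-4-methylhex-3-en-1-yl}-5-[(tert-butyldimethylsilyl)oxy]pent-2-enoate | CC(=O)OC[C@]1(C)O[C@H]1CC/C(C)=C/CC/C(C(=O)OC)=C/CCO[Si](C)(C)C(C)(C)C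
A6 | alternative 2 | methyl 19-acetoxy-12-[(tert-butyldimethylsilyl)oxy]-3β-hydroxy-13,14,15,16-tetranorlabdan-17-oate (8β-H) | C[C@]12CC[C@H](O)[C@](C)(COC(C)=O)[C@@H]1CC[C@@H](C(=O)OC)[C@@H]2CCO[Si](C)(C)C(C)(C)C
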